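The amounts come first. The flask holds 20 mM of J and as much D against 0.400 mM of X, so whatever X binds takes hardly any of the J. The reckoning here therefore freezes c_J and c_D against the loading: between 2 mol% and 3 mol%, at one charge of J and one conversion, each X is taken to meet the same surroundings, and the rate of making E should then scale with the X charged.

| flask | J | D | X | remark |
|---|---|---|---|---|
| south-west | 13 mM | 1 equiv | 2 mol% | run made earlier |
| south-east | 30 mM | 1 equiv | 2 mol% | run made earlier |
| east | 20 mM | 1 equiv | 3 mol% | run made earlier |
| flask | 20 mM | 1.00 equiv | 2 mol% |  |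

- south-west (time / h: E / %, J / %): 4.00: 15.0, 85.4; 8.00: 24.3, 72.0; 10.0: 32.5, 66.2; 15.0: 46.0, 55.2
- south-east (time / h: E / %, J / %): 2.00: 9.4, 90.5; 5.00: 23.8, 77.7; 10.0: 43.8, 55.1; 15.0: 61.1, 38.1
- east (time / h: E / %, J / %): 1.00: 7.3, 90.4; 2.50: 12.7, 83.5; 6.00: 34.4, 63.1; 15.0: 72.6, 27.9

(readings scatter by 1 percentage point)

- the analysis behind the earlier runs scatters by 1 percentage point, standard deviation
- what is bound to the catalyst counts as converted

1. apparent order in X when 10 % of the J are converted (percent change of the rate of making E for one percent more X charged)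

The tables can test this at nearly equal conversion, near a third. East has E 34.4 % at 6.00 h, which gives 1.91 h⁻¹: this is T, the E made per X charged per hour since the start, a mean turnover frequency. South-west, with E 32.5 % at 10.0 h, gives 1.62 h⁻¹. South-east brackets that conversion with its readings at 5.00 h and 10.0 h, whose T values average 2.28 h⁻¹.

T reads higher in south-east than in south-west, where J and D are charged together at 1 equiv, but the geometric mean of those two charges of J is 19.7 mM, close to the 20 mM of east. So, taking T as a power of the charge, the geometric mean of the two T values, 1.93 h⁻¹, stands for 2 mol% at that charge. Against east's T, this gives an order of 0.980, and one point of scatter in the east reading moves it by 0.0717. The reckoning here carries that order to the 10 % asked.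

The forecast differs, setting 0.7 within 0.45 to 0.95, with the words “some catalyst is parked off-cycle”.

The flask gives 1.0.

    J + X ⇌ G (K = 60.0 M⁻¹, k = 18000 M⁻¹ h⁻¹)
    D + X ⇌ L (K = 28.0 M⁻¹, k = 2300 M⁻¹ h⁻¹)
    L → X + Z (k = 7.40 h⁻¹)
    G → X + E (k = 4.90 h⁻¹)

In the flask at 5.44 h, G falls back to J and X 61 times faster than it goes on to E. In the flask at 12.0 h, the relaxation half-life of J + X and G by the step J + X ⇌ G alone is 0.0833 min, far shorter than the hours of the run. In this flask, T is 2.01 h⁻¹ at 6.00 h with E 24.1 %, and 1.87 h⁻¹ at 12.0 h with E 44.9 %.

The numbers in the tables are calculated with made-up constants.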